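The constants are invented; the flask was simulated.

Two questions are put to this flask, and I reach both by building it up one process at a time around a ceiling on the target.

electrophile 0.41 M (fed, over 20 s); solid nucleophile 0.615 M; time 1.5 min

- part of the electrophile that has reacted at 1.5 min
- share of free nucleophile in free nucleophile and protonated nucleophile together, at 1.5 min

    solid nucleophile ⇌ nucleophile, rate k1*(cs1 - [nucleophile]) while solid is left; crystals form when [nucleophile] > cs1 (cs1 = 0.15 M, k1 = 0.12 s⁻¹)
    electrophile + target → side product (k2 = 0.24 M⁻¹ s⁻¹)
    nucleophile + acid set free ⇌ protonated nucleophile, settled at all times (K3 = 7000 M⁻¹)
    electrophile + nucleophile → acid set free + target (k4 = 0.15 M⁻¹ s⁻¹)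

- percent here means electrophile units held: one side product counts as two
- solid nucleophile is a solid; its amount is given per volume of the solution
- at the start none of the solid nucleophile is in solution
- run time (flask): 1.5 min

First the main step alone, with c(nucleophile) held at the solubility: a pseudo-first-order loss of electrophile. Fed electrophile has on average spent 80.0 s in the flask, so

c = 83.5%

Now the side step. Target climbs towards 0.0938 M, the target ceiling, the concentration at which the side step destroys target as fast as the main step makes it: main constant times c(nucleophile) over side constant. That is about a quarter of the charge. At the ceiling both steps take electrophile equally, and assuming this throughout, which overstates, gives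

c = 97.3%

Then the rest. The acid constant times the solubility is 1050, so each coupling costs two nucleophiles, and while solid is left I let dissolving balance that demand:

c(nucleophile) = 0.15 M × 0.12 s⁻¹ / (0.12 s⁻¹ + 2 × 0.15 M⁻¹ s⁻¹ × c(electrophile))

With electrophile at 0.205 M this gives 0.0992 M, and my estimate becomes

c = 90.7%

With the electrophile left by that estimate, the same balance gives free nucleophile of 0.137 M late in the run, and the ceiling becomes 0.0856 M. Electrophile consumed is twice the couplings minus target held, and I take target at that ceiling, so

protonated nucleophile = (electrophile consumed + target) / 2 = 0.229 M

fr = 37.4%

The forecast, slightly different from mine, gives 90% and 38%, expecting that “free nucleophile should sit near 0.13 M”. The simulation gives 88.6% and 37.8%.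

At 1.50 min this flask holds 0.0647 M of target, below the ceiling of 0.0813 M reckoned from the 0.130 M of free nucleophile then present. Ceiling over target is by its definition the rate of electrophile use by coupling over that by the side step, and in this flask at that time coupling uses electrophile 1.3 times as fast as the side step. The neighbour flask charged with 0.25 M of electrophile has its ceiling, reckoned from its 0.138 M of free nucleophile, at 0.0863 M and holds 0.0635 M of target, which is 25.4% of its charge, beside 64.5% as side product.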